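## Retrosynthetic overview

1. The target is the (2S)-flavanone (at C2: O1 > C1′ > C3 > H). The last operation only frees the 4′-phenol from a benzyl ether (7 ⇐ 6).
2. The key disconnection is the C2–C1′ bond between ring C and ring B: 6 ⇐ 5,6,7-trimethoxychromone 4 + arylboronic acid 5. A Rh(I)-catalysed enantioselective 1,4-arylation joins the two halves, creates the only stereocentre and lowers ring C from the pyranone to the dihydropyranone level in one operation.
3. Enabling feature: in ring C the stereocentre C2 lies β to the C4 ketone and α to O1. Its planar precursor is therefore the C2=C3–C4=O vinylogous ester of a 4H-chromen-4-one, a flat achiral acceptor whose only acceptor carbon is the unsubstituted C2.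
4. Ring order: ring A is bought (phenol 1). Ring C is closed by O1–C2 bond formation from acetophenone 2 through an enaminone. Ring B is bought within 5 and attached last.

Key step: step 3

Assumption: the (S)-configured biaryl bisphosphine is taken to induce the same spatial sense on chromone 4 as on 2-cyclohexenone (aryl to the Re face of C2). The antipodal ligand is equally available.

## Route

Step 1
Reactants: 1 3,4,5-trimethoxyphenol
Product: 2 1-(6-hydroxy-2,3,4-trimethoxyphenyl)ethan-1-one
Conditions: Ac2O (1.2 equiv), BF3·OEt2 (excess), 0 to 70 °C; then H2O
Reagents that add atoms: acetic anhydride, CC(=O)OC(C)=O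
Why: Friedel–Crafts acylation of a very electron-rich phenol whose two free ring positions (ortho to OH) are equivalent by symmetry, so only one ketone can form, the hydrogen-bonded ortho-hydroxy ketone is deactivated towards a second acylation, BF3 at this temperature leaves the aryl methyl ethers intact, and no stereocentre is created.

Step 2
Reactants: 2 1-(6-hydroxy-2,3,4-trimethoxyphenyl)ethan-1-one
Product: 4 5,6,7-trimethoxy-4H-chromen-4-one, via enaminone 3 (not isolated)
Conditions: Me2NCH(OMe)2 (2 equiv), toluene, 100 °C; evaporate; then conc. HCl, CH2Cl2, 40 °C
Reagents that add atoms: N,N-dimethylformamide dimethyl acetal, COC(OC)N(C)C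
Why: Aminomethylenation of the methyl ketone with an amide acetal gives the push–pull enaminone 3, and acid then promotes conjugate addition of the ortho-phenol oxygen to the β-carbon followed by loss of dimethylamine (addition–elimination, 6-endo-trig closure of the O1–C2 bond, the standard enaminone synthesis of chromones), which forms ring C without any stereocentre.

Step 3
Reactants: 4 5,6,7-trimethoxy-4H-chromen-4-one; 5 [4-(benzyloxy)-3-methoxyphenyl]boronic acid
Product: 6 (2S)-2-[4-(benzyloxy)-3-methoxyphenyl]-5,6,7-trimethoxy-2,3-dihydro-4H-chromen-4-one
Conditions: [Rh(OH)(cod)]2 (1.5 mol %), (S)-MeO-F12-BIPHEP [(S)-2,2′-bis[bis(3,4,5-trifluorophenyl)phosphino]-6,6′-dimethoxybiphenyl, 3.3 mol %], 5 (1.5 equiv), CH2Cl2/H2O, 20 °C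
Reagents that add atoms: none
Why: Transmetalation of 5 to the hydroxo-Rh(I) bisphosphine complex gives an aryl-Rh(I) species that binds the C2=C3 bond of the pyranone ring of 4, migratory insertion carries the aryl carbon C1′ to C2 (β to C4=O), and water protonates the resulting oxa-π-allyl rhodium enolate at C3, which frees 6 and boric acid and restores Rh–OH. The closest known reaction type is the Hayashi–Miyaura asymmetric 1,4-addition of arylboronic acids, which is established for 4H-chromen-4-ones, C5/C7-oxygenated ones included, with electron-poor atropisomeric bisphosphines. No ring is closed: ring C is kept and passes from the pyranone to the dihydropyranone level while the A/C bicycle and ring B become joined. The single new stereocentre C2 is controlled by the catalyst alone, because 4 is flat and achiral: one P-aryl ring of the (S)-biaryl ligand blocks half of the free coordination site so that the alkene should bind through its C3-Si (= C2-Re) face, and aryl delivery to the Re face of C2 should give the 2S configuration, the same spatial sense in which (S)-biaryl bisphosphines give (S)-3-arylcyclohexanones. The step needs 1,4- over 1,2-selectivity and no second arylation of the product ketone, which the peri 5-methoxy group and the electron-rich ring A secure by shielding and deactivating C4=O, while C2 is the only acceptor carbon so that regiochemistry is not in question. It also needs configurational stability of 6, secured by the base-free medium at 20 °C (no E1cB opening of ring C to the 2′-hydroxychalcone) and by the benzyl ether, which prevents quinone-methide-type ionisation of the C2–O1 bond by a free 4′-phenol.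

Step 4
Reactants: 6 (2S)-2-[4-(benzyloxy)-3-methoxyphenyl]-5,6,7-trimethoxy-2,3-dihydro-4H-chromen-4-one
Product: 7 Agecorynin E, (2S)-2-(4-hydroxy-3-methoxyphenyl)-5,6,7-trimethoxy-2,3-dihydro-4H-chromen-4-one
Conditions: H2 (1 atm), 10 % Pd/C, EtOAc, 20 °C
Reagents that add atoms: none
Why: Catalytic hydrogenolysis of a benzyl aryl ether under neutral conditions at ambient pressure should be faster than cleavage of the cyclic C2–O1 bond or reduction of the hindered, electron-rich C4 ketone, and because no base or acid is present C2 should keep its S configuration.

## Compound list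

1 | 3,4,5-trimethoxyphenol | COc1cc(O)cc(OC)c1OC | starting material
2 | 1-(6-hydroxy-2,3,4-trimethoxyphenyl)ethan-1-one | CC(=O)c1c(O)cc(OC)c(OC)c1OC | intermediate
3 | (E)-3-(dimethylamino)-1-(6-hydroxy-2,3,4-trimethoxyphenyl)prop-2-en-1-one (enaminone, not isolated) | CN(C)/C=C/C(=O)c1c(O)cc(OC)c(OC)c1OC | intermediate
4 | 5,6,7-trimethoxy-4H-chromen-4-one | COc1cc2occc(=O)c2c(OC)c1OC | intermediate
5 | [4-(benzyloxy)-3-methoxyphenyl]boronic acid | COc1cc(B(O)O)ccc1OCc1ccccc1 | starting material
6 | (2S)-2-[4-(benzyloxy)-3-methoxyphenyl]-5,6,7-trimethoxy-2,3-dihydro-4H-chromen-4-one | COc1cc([C@@H]2CC(=O)c3c(cc(OC)c(OC)c3OC)O2)ccc1OCc1ccccc1 | intermediate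
7 | Agecorynin E, (2S)-2-(4-hydroxy-3-methoxyphenyl)-5,6,7-trimethoxy-2,3-dihydro-4H-chromen-4-one | COc1cc([C@@H]2CC(=O)c3c(cc(OC)c(OC)c3OC)O2)ccc1O | target

## Step count and risks

Total step count: 4.
Longest linear sequence: 4 (1 → 2 → 4 → 6 → 7). Compound 5 is bought and enters at step 3.

**Step 3.** Migratory insertion into the electron-rich vinylogous ester may be slow, so that the boronic acid is lost by protodeboronation. Facial selectivity may also be insufficient, or enantiopurity may erode through reversible opening of ring C.

The fallback sets out from 4 (with 5) and comes back at 6. It separates bond formation from creation of the stereocentre.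
- The same C2–C1′ bond would be made by a Pd(II)-catalysed oxidative boron-Heck arylation of 4 with 5 (Pd(II) salt, terminal oxidant such as O2 or DDQ). This should give the achiral flavone 2-[4-(benzyloxy)-3-methoxyphenyl]-5,6,7-trimethoxy-4H-chromen-4-one F1.
- Asymmetric hydrogenation of the pyranone ring with a chiral Ru–N-heterocyclic-carbene catalyst under H2 pressure would deliver hydrogen to one face. This should give the cis alcohol (2S,4S)-2-[4-(benzyloxy)-3-methoxyphenyl]-5,6,7-trimethoxychroman-4-ol F2.
- Dess–Martin oxidation of the C4 alcohol in CH2Cl2 would then return to 6 without touching C2.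

**Step 4.** Over-reduction may occur, either as hydrogenolytic opening of ring C at the benzylic C2–O1 bond or as reduction of the C4 ketone. Configuration may also be lost on prolonged contact of the free 4′-hydroxyflavanone with the catalyst.

The fallback sets out from 4 and comes back at 7. It removes every reductive operation by changing the phenol mask.
- The purchasable [4-(tert-butyldimethylsilyloxy)-3-methoxyphenyl]boronic acid F3 would be added to 4 by the asymmetric 1,4-arylation of step 3. This should give (2S)-2-[4-(tert-butyldimethylsilyloxy)-3-methoxyphenyl]-5,6,7-trimethoxy-2,3-dihydro-4H-chromen-4-one F4.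
- The aryl silyl ether would be cleaved with the weakly acidic fluoride source Et3N·3HF in THF at 0 to 20 °C. No free phenoxide is generated, which should lead to 7.

**Step 2.** The amide acetal may O-methylate the phenol, or the hindered, twisted 2,6-disubstituted aryl methyl ketone may condense incompletely.

The fallback sets out from 2 and comes back at 4. It replaces the thermal aminomethylenation by enolate chemistry.
- Claisen C-formylation of the dianion of 2 (NaH, ethyl formate, THF, 0 to 20 °C) should give, after acidification, the β-ketoaldehyde in its cyclic hemiacetal form, 2-hydroxy-5,6,7-trimethoxychroman-4-one F5.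
- Acid-catalysed dehydration (cat. p-TsOH, toluene, warm) would then give 4.

## Further compounds

F1 | step 3 | 2-[4-(benzyloxy)-3-methoxyphenyl]-5,6,7-trimethoxy-4H-chromen-4-one | COc1cc(-c2cc(=O)c3c(cc(OC)c(OC)c3OC)o2)ccc1OCc1ccccc1
F2 | step 3 | (2S,4S)-2-[4-(benzyloxy)-3-methoxyphenyl]-5,6,7-trimethoxychroman-4-ol | COc1cc([C@@H]2C[C@H](O)c3c(cc(OC)c(OC)c3OC)O2)ccc1OCc1ccccc1
F3 | step 4 | [4-(tert-butyldimethylsilyloxy)-3-methoxyphenyl]boronic acid | COc1cc(B(O)O)ccc1O[Si](C)(C)C(C)(C)C
F4 | step 4 | (2S)-2-[4-(tert-butyldimethylsilyloxy)-3-methoxyphenyl]-5,6,7-trimethoxy-2,3-dihydro-4H-chromen-4-one | COc1cc([C@@H]2CC(=O)c3c(cc(OC)c(OC)c3OC)O2)ccc1O[Si](C)(C)C(C)(C)C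
F5 | step 2 | 2-hydroxy-5,6,7-trimethoxychroman-4-one (racemic, configurationally labile hemiacetal) | OC1CC(=O)c2c(cc(OC)c(OC)c2OC)O1
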